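**Plan**

1. Numbering (nerolidol type): C1=C2, C3 (carbinol carbon), C4, C5, C6 (CHBr), then the oxane ring C7 (C–CH3), C8, C9, C10 (CHBr), C11 (CMe2) and O.
2. Cuts: first O–Si at C3. Then, together, the ring bonds C7–C8 and O–C11 plus C10–Br, which opens the oxane to methyl ketone 8 and a homoprenyl (4-methylpent-3-enyl) Grignard reagent. Then C7–CH3, C6–Br and the C6–C7 homologation carbon, back to the C6=CMe2 alkene of (S)-linalool.
3. Enabling feature: the oxane oxygen lies between two fully substituted carbons. C7 is a former ketone carbon that keeps its oxygen, and C11 is the Markovnikov CMe2 end of a prenyl alkene. The ring arc C8–C11 is a homoprenyl unit, and C6–Br/C7–O is the anti bromohydrin pattern that an α-bromo ketone gives on addition.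
4. Both C–Br carbons are neopentyl-like, so neither bromide is made by SN2. C6–Br is set while C7 is still sp2, and C10–Br comes from bromonium opening.
5. Forward order: the chain C1–C7 is built from linalool, the only ring (the oxane) arises in step 8, and desilylation follows.
6. Stereochemistry: C3 is bought with (S)-linalool, C6 is set by enamine catalysis, C7 is relayed from C6 in the key step, and C10 is set by a chiral Lewis base catalyst in the same step.

Key step: step 8

Assumption 1: (S)-(+)-linalool (coriandrol) is taken as a commercial chiral-pool material of high enantiomeric purity.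
Assumption 2: the sense of induction of the thiophosphoramide catalyst on this alkenol is not established. The (R)-catalyst is written and stands for whichever antipode delivers bromine to the Si face of C10.

**Step 1**
Reactants: 1 (S)-linalool
Product: 2 (3S)-3,7-dimethyl-3-(triethylsilyloxy)octa-1,6-diene
Conditions: TESOTf, 2,6-lutidine, CH2Cl2, −78 to 0 °C
Reagents that add atoms: triethylsilyl trifluoromethanesulfonate, CC[Si](CC)(CC)OS(=O)(=O)C(F)(F)F
Why: O-silylation of the hindered tertiary allylic alcohol with the silyl triflate masks the hydroxyl, which would otherwise be deprotonated in steps 5 and 8 and could displace the C6 bromide; C3 is not touched.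

**Step 2**
Reactants: 2 TES ether of linalool
Product: 3 (4S)-4-methyl-4-(triethylsilyloxy)hex-5-enal
Conditions: O3 (1 equiv, Sudan Red 7B end point), CH2Cl2, −78 °C; then Me2S, −78 °C to rt
Reagents that add atoms: ozone, [O-][O+]=O
Why: Ozonolysis with reductive work-up cleaves the electron-rich trisubstituted alkene well before the monosubstituted vinyl group, which is hindered and deactivated by the adjacent silyloxy carbon.

**Step 3**
Reactants: 3 (4S)-4-methyl-4-(triethylsilyloxy)hex-5-enal
Product: 5 (5S)-5-methyl-5-(triethylsilyloxy)hept-6-enal, via methyl enol ether 4 (not isolated)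
Conditions: MeOCH2PPh3Cl, KHMDS, THF, −78 to 0 °C; then TsOH·H2O (cat.), acetone–H2O, 0 °C
Reagents that add atoms: (methoxymethyl)triphenylphosphonium chloride, COC[P+](c1ccccc1)(c1ccccc1)c1ccccc1.[Cl-]; water, O
Why: Wittig methoxymethylenation followed by enol ether hydrolysis adds C7 as an aldehyde carbon, and the fast enol ether hydrolysis should be over before the hindered tertiary TES ether is attacked.

**Step 4**
Reactants: 5 (5S)-5-methyl-5-(triethylsilyloxy)hept-6-enal
Product: 6 (2R,5S)-2-bromo-5-methyl-5-(triethylsilyloxy)hept-6-enal
Conditions: (R)-α,α-diphenylprolinol trimethylsilyl ether (5 mol %), NBS (slow addition), HFIP–H2O, 0 °C; short silica plug, used at once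
Reagents that add atoms: N-bromosuccinimide, O=C1CCC(=O)N1Br
Why: In this organocatalytic enamine α-bromination of an aldehyde, the bulky group of the (R)-catalyst shields one face of the E-enamine, so Br+ enters from the other face and sets C6 as R independently of the remote C3.

**Step 5**
Reactants: 6 (2R,5S)-2-bromo-5-methyl-5-(triethylsilyloxy)hept-6-enal
Product: 7 (3R,6S)-3-bromo-6-methyl-6-(triethylsilyloxy)oct-7-en-2-ol (mixture of C2 epimers)
Conditions: MeMgBr (1.1 equiv), Et2O, −78 °C; pH 7 buffer added at −78 °C
Reagents that add atoms: methylmagnesium bromide, C[Mg]Br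
Why: Grignard 1,2-addition to the α-bromo aldehyde at −78 °C outruns enolisation, the cold quench keeps the alkoxide from closing onto C6, and the new carbinol centre needs no control because step 6 erases it.

**Step 6**
Reactants: 7 (3R,6S)-3-bromo-6-methyl-6-(triethylsilyloxy)oct-7-en-2-ol
Product: 8 (3R,6S)-3-bromo-6-methyl-6-(triethylsilyloxy)oct-7-en-2-one
Conditions: Dess–Martin periodinane, CH2Cl2, 0 °C to rt
Reagents that add atoms: none
Why: Dess–Martin oxidation runs without base or strong acid, so the epimerisable C6–Br centre next to the new ketone should keep its R configuration.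

**Step 7**
Reactants: 9 5-bromo-2-methylpent-2-ene
Product: 10 (4-methylpent-3-en-1-yl)magnesium bromide (Et2O solution, titrated)
Conditions: Mg turnings, I2 (trace), Et2O, gentle reflux, then rt
Reagents that add atoms: magnesium, [Mg]
Why: Grignard formation by magnesium insertion into the primary C–Br bond gives the homoallylic reagent, which stays in its open-chain form.

**Step 8**
Reactants: 8 (3R,6S)-3-bromo-6-methyl-6-(triethylsilyloxy)oct-7-en-2-one; 10 (4-methylpent-3-en-1-yl)magnesium bromide
Product: 13 [(3S,6R)-6-bromo-6-[(2S,5S)-5-bromo-2,6,6-trimethyloxan-2-yl]-3-methylhex-1-en-3-yl]oxy(triethyl)silane (TES ether of the target), via magnesium alkoxide 11 (not isolated), via bromohydrin alkenol 12 (not isolated)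
Conditions: 10 (1.05 equiv), Et2O–toluene, −78 °C; AcOH (1.05 equiv), −78 °C; then (R)-BINOL-derived thiophosphoramide (10 mol %), DBDMH (0.55 equiv), toluene–CH2Cl2, −78 °C
Reagents that add atoms: 1,3-dibromo-5,5-dimethylhydantoin, CC1(C)N(Br)C(=O)N(Br)C1=O
Why: Proposed new method: 10 adds to the carbonyl carbon of 8 (C7–C8), alkoxide 11 is protonated in the cold so that it cannot displace the neighbouring bromide, and the sulfur Lewis base of the catalyst then passes Br+ from the hydantoin to the C10=C11 alkene of 12, whose bromonium ion is opened anti by the C7 hydroxyl at the CMe2 end (O–C11). The closest known reaction types are the Cornforth-type Grignard addition to α-halo ketones, the NBS or TBCO bromoetherification of tertiary 5-methylhex-4-enyl alcohols to 3-bromo-2,2-dimethyloxanes, and the thiophosphoramide-catalysed enantioselective bromonium-induced cyclisation of terminal prenyl groups; what is new is the oxygen terminator under catalyst control and the telescoping of both events. The oxane closes in the 6-endo mode through a chair in which the new C10–Br bond is equatorial and antiperiplanar to the new O–C11 bond. C7 (S) is controlled by C6: in the Cornforth/polar Felkin–Anh arrangement the C6–Br bond lies anti to the incoming carbon and the nucleophile passes the C6–H, which gives the anti bromohydrin pattern of the target. C10 (S) is controlled by the catalyst, which has to deliver bromine to the Si face of C10, because the two chairs (C6 arm axial or C7 methyl axial) each carry one 1,3-diaxial contact with a C11 methyl group and leave the substrate with little bias of its own. The step needs 1,2-addition over enolisation and Br/Mg exchange (−78 °C, activated α-bromo ketone), bromination of the trisubstituted alkene rather than the vinyl group (monosubstituted and deactivated by the adjacent silyloxy carbon), and 6-endo over 5-exo opening (tertiary cation character at C11).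

**Step 9**
Reactants: 13 TES ether of the target
Product: 14 (3S,6R)-6-bromo-6-[(2S,5S)-5-bromo-2,6,6-trimethyloxan-2-yl]-3-methylhex-1-en-3-ol (target)
Conditions: HF·pyridine, pyridine, THF, 0 °C
Reagents that add atoms: none
Why: Fluoride-driven desilylation under buffered, non-basic conditions frees the tertiary allylic alcohol as the neutral hydroxyl, so neither ionisation at C3 nor internal displacement of the hindered C6 bromide should occur.

**Compound list**
1 | (S)-(+)-linalool, (3S)-3,7-dimethylocta-1,6-dien-3-ol | C=C[C@@](C)(O)CCC=C(C)C | starting material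
2 | (3S)-3,7-dimethyl-3-(triethylsilyloxy)octa-1,6-diene | C=C[C@@](C)(O[Si](CC)(CC)CC)CCC=C(C)C | intermediate
3 | (4S)-4-methyl-4-(triethylsilyloxy)hex-5-enal | C=C[C@@](C)(O[Si](CC)(CC)CC)CCC=O | intermediate
4 | (3S)-7-methoxy-3-methyl-3-(triethylsilyloxy)hepta-1,6-diene (E/Z mixture, not isolated) | C=C[C@@](C)(O[Si](CC)(CC)CC)CCC=COC | intermediate
5 | (5S)-5-methyl-5-(triethylsilyloxy)hept-6-enal | C=C[C@@](C)(O[Si](CC)(CC)CC)CCCC=O | intermediate
6 | (2R,5S)-2-bromo-5-methyl-5-(triethylsilyloxy)hept-6-enal | C=C[C@@](C)(O[Si](CC)(CC)CC)CC[C@@H](Br)C=O | intermediate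
7 | (3R,6S)-3-bromo-6-methyl-6-(triethylsilyloxy)oct-7-en-2-ol (C2 epimers) | C=C[C@@](C)(O[Si](CC)(CC)CC)CC[C@@H](Br)C(C)O | intermediate
8 | (3R,6S)-3-bromo-6-methyl-6-(triethylsilyloxy)oct-7-en-2-one | C=C[C@@](C)(O[Si](CC)(CC)CC)CC[C@@H](Br)C(C)=O | intermediate
9 | 5-bromo-2-methylpent-2-ene | CC(C)=CCCBr | starting material
10 | (4-methylpent-3-en-1-yl)magnesium bromide | CC(C)=CCC[Mg]Br | intermediate
11 | bromomagnesium alkoxide of 12 (not isolated) | C=C[C@@](C)(O[Si](CC)(CC)CC)CC[C@@H](Br)[C@](O[Mg]Br)(C)CCC=C(C)C | intermediate
12 | (3S,6R,7S)-6-bromo-3,7,11-trimethyl-3-(triethylsilyloxy)dodeca-1,10-dien-7-ol (not isolated) | C=C[C@@](C)(O[Si](CC)(CC)CC)CC[C@@H](Br)[C@](O)(C)CCC=C(C)C | intermediate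
13 | [(3S,6R)-6-bromo-6-[(2S,5S)-5-bromo-2,6,6-trimethyloxan-2-yl]-3-methylhex-1-en-3-yl]oxy(triethyl)silane | C=C[C@@](C)(O[Si](CC)(CC)CC)CC[C@@H](Br)[C@]1(C)CC[C@H](Br)C(C)(C)O1 | intermediate
14 | (3S,6R)-6-bromo-6-[(2S,5S)-5-bromo-2,6,6-trimethyloxan-2-yl]-3-methylhex-1-en-3-ol | C=C[C@@](C)(O)CC[C@@H](Br)[C@]1(C)CC[C@H](Br)C(C)(C)O1 | target

Total steps: 9. Longest linear sequence: 8 (steps 1–6, 8, 9).

**Steps most likely to fail**

**Step 8 (labelled step).**
- What may go wrong: facial selection at C10 may be weak or wrong if bromine transfer promoted by the magnesium salts outruns the catalyst. Other failure modes are 5-exo closure, enolisation or Br/Mg exchange of the ketone, and closure of the alkoxide onto C6.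
- Fallback (from 8 and 10, back at 13): the event is split into its two known reactions, and control at C10 is replaced by separation. The addition is quenched with aqueous NH4Cl at −78 °C and alcohol 12 is isolated. Uncatalysed 6-endo bromoetherification with NBS in HFIP at 0 °C should then give 13 together with the (10R)-epimer of 13 F1. The two are separated by chromatography.

**Step 4.**
- What may go wrong: the configuration of the α-bromo aldehyde may erode through enolisation or renewed enamine formation. Double bromination and bromination of the catalyst are also possible.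
- Fallback (from 5, back at 8; steps 4–6 are bypassed): auxiliary control replaces catalysis.
  - Pinnick oxidation gives (5S)-5-methyl-5-(triethylsilyloxy)hept-6-enoic acid F2.
  - DCC/DMAP coupling with (R)-4-benzyloxazolidin-2-one gives the N-acyl oxazolidinone F3.
  - Boron enolate formation (Bu2BOTf, i-Pr2NEt) and NBS at −78 °C give the (2R)-α-bromo imide F4, which is purified as a single diastereomer.
  - Me(MeO)NH·HCl/AlMe3 gives the α-bromo Weinreb amide F5.
  - MeMgBr at −78 °C then gives 8.

**Step 2.**
- What may go wrong: ozone may attack the vinyl group, or the aldehyde may be over-oxidised.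
- Fallback (from 2, back at 3): the cleavage is done in two neutral stages. OsO4 (cat.)/NMO dihydroxylation of the more electron-rich trisubstituted alkene gives the 6,7-diol F6. NaIO4 glycol cleavage then gives 3.

**Further compounds**
F1 | step 8 | (10R)-epimer of 13, [(3S,6R)-6-bromo-6-[(2S,5R)-5-bromo-2,6,6-trimethyloxan-2-yl]-3-methylhex-1-en-3-yl]oxy(triethyl)silane | C=C[C@@](C)(O[Si](CC)(CC)CC)CC[C@@H](Br)[C@]1(C)CC[C@@H](Br)C(C)(C)O1
F2 | step 4 | (5S)-5-methyl-5-(triethylsilyloxy)hept-6-enoic acid | C=C[C@@](C)(O[Si](CC)(CC)CC)CCCC(=O)O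
F3 | step 4 | (4R)-4-benzyl-3-[(5S)-5-methyl-5-(triethylsilyloxy)hept-6-enoyl]oxazolidin-2-one | C=C[C@@](C)(O[Si](CC)(CC)CC)CCCC(=O)N1[C@H](Cc2ccccc2)COC1=O
F4 | step 4 | (4R)-4-benzyl-3-[(2R,5S)-2-bromo-5-methyl-5-(triethylsilyloxy)hept-6-enoyl]oxazolidin-2-one | C=C[C@@](C)(O[Si](CC)(CC)CC)CC[C@@H](Br)C(=O)N1[C@H](Cc2ccccc2)COC1=O
F5 | step 4 | (2R,5S)-2-bromo-N-methoxy-N,5-dimethyl-5-(triethylsilyloxy)hept-6-enamide | C=C[C@@](C)(O[Si](CC)(CC)CC)CC[C@@H](Br)C(=O)N(C)OC
F6 | step 2 | (6S)-2,6-dimethyl-6-(triethylsilyloxy)oct-7-ene-2,3-diol (C3 epimers) | C=C[C@@](C)(O[Si](CC)(CC)CC)CCC(O)C(C)(C)O
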